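**Plan**
- Retrosynthesis: cut C2–C3 (ring closure of the ten-membered ring), the lactone C8–C17 bond, C8–C9 (aldol), C4–C5 (Stille), and last the C10–C11 and C12–C13 bonds of the cyclohexane ring.
- Enabling feature: ring carbons C13–C14–C1–C10 fold back into a strained cyclobutanone (C13, the later acetoxy carbinol, as ketone). C11–C12 with exocyclic C20 is an allyl unit, hung as an ether on the C9 hydroxymethyl arm of C10; strain release inserts it into the C13–C10 bond.
- Forward order: ketene [2+2] gives the cyclobutanone; ring expansion gives ring A fused to a temporary tetrahydrofuran; ring A is oxygenated (¹O2, OsO4). The tether is then oxidised to a lactone and converted into the spiro-epoxide and the C9 aldehyde. Aldol, Evans–Tishchenko and Stille steps add C3–C8; the γ-lactone closes; Nozaki–Hiyama–Kishi closes the ten-membered ring.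
- Stereochemistry: E-alkene geometry fixes C1/C10; kinetic resolution in the ring expansion gives the absolute configuration. The axial C15 methyl directs ¹O2 (C11, C14); hydroxyl-directed osmylation sets C12, C13. A reagent-controlled aldol sets C9, 1,3-anti reduction sets C7, lactone closure sets C8/C17, and the macrocyclisation sets C2.

Key step: step 6

Remark: positions are named by the briarane numbering of the target (C1–C20). Metal-bound transients (enolates, acetylides, organochromium species, rhodacycles) count as part of one operation and carry no number.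
Remark: 6 and 7 are racemates; their SMILES show the enantiomer that is carried on.

**Step 1**
Reactants: 1 prenol (3-methylbut-2-en-1-ol); 2 allyl bromide
Product: 3 allyl prenyl ether
Conditions: NaH, THF, 0 → 25 °C
Reagents that add atoms: none
Why: Williamson ether synthesis of a primary alkoxide with an allylic bromide; no stereocentre.

**Step 2**
Reactants: 3 allyl prenyl ether
Product: 4 (2E)-2-methyl-4-(allyloxy)but-2-en-1-ol
Conditions: SeO2 (cat.), t-BuOOH, CH2Cl2, 25 °C
Reagents that add atoms: tert-butyl hydroperoxide, CC(C)(C)OO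
Why: SeO2 allylic oxidation (ene reaction, then [2,3] shift) is selective for the (E)-methyl group at the more substituted end of a trisubstituted alkene.

**Step 3**
Reactants: 4 (2E)-allylic alcohol
Product: 5 TBS ether of 4
Conditions: TBSCl, imidazole, DMF, 25 °C
Reagents that add atoms: tert-butyldimethylsilyl chloride, CC(C)(C)[Si](C)(C)Cl
Why: Standard silylation of a primary alcohol; it protects the future C2 oxygen.

**Step 4**
Reactants: 5 TBS ether
Product: 6 racemic 4-(allyloxymethyl)-2,2-dichloro-3-methyl-3-(TBS-oxymethyl)cyclobutanone (allyloxymethyl cis to methyl)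
Conditions: Cl3CCOCl, Zn(Cu), Et2O/DME, 20 °C, ultrasound
Reagents that add atoms: trichloroacetyl chloride, ClC(Cl)(Cl)C(Cl)=O
Why: Ketene–alkene [2+2] cycloaddition of dichloroketene at the more nucleophilic trisubstituted alkene; the carbonyl carbon bonds to the less substituted alkene carbon, and the suprafacial addition turns the E geometry into the C9-cis-to-C15 relationship at C10/C1.

**Step 5**
Reactants: 6 dichlorocyclobutanone
Product: 7 racemic (2S*,3S*)-2-(allyloxymethyl)-3-methyl-3-(TBS-oxymethyl)cyclobutanone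
Conditions: Zn, AcOH, 25 °C
Reagents that add atoms: none
Why: Reductive dechlorination of an α,α-dichloroketone by zinc; the two ring stereocentres are not touched.

**Step 6**
Reactants: 7 racemic cyclobutanone
Product: 8 (3aR,7S,7aS)-7-methyl-7-(TBS-oxymethyl)hexahydro-2-benzofuran-5(3H)-one (C13 ketone; temporary tetrahydrofuran C10–C9–O–C20–C11)
Conditions: [Rh(C2H4)2Cl]2 (cat.), (R)-DTBM-SEGPHOS, 1,4-dioxane, 30 °C, stopped near half conversion
Reagents that add atoms: none
Why: Monovalent rhodium inserts oxidatively into the strained C13–C10 acyl–alkyl bond of the cyclobutanone, the tethered allyl ether undergoes migratory insertion, and C–C reductive elimination gives the cyclohexanone, so C10–C11 and C12–C13 form in one operation. The closest known reaction type is the rhodium-catalysed intramolecular "cut-and-sew" carboacylation of alkenes by cyclobutanones, including its kinetic-resolution variant with chiral bisphosphines. The six-membered carbocycle closes as a formal [4+2] ring expansion of the four-membered ring, and the temporary tetrahydrofuran closes by 5-exo insertion of the alkene (C11 to C10, C12 to the acyl carbon). C10 keeps its configuration because C–C oxidative addition and reductive elimination go with retention, C1 is untouched, and the new C11 centre (trans ring fusion expected from the fused rhodacycle) is erased in step 7. Two selectivities are needed: cleavage of the more substituted C13–C10 bond and not C13–C14, secured by the tether because only that rhodacycle can reach the alkene and turn over; and discrimination between the enantiomers of 7, secured by the chiral ligand pocket next to the C1 quaternary centre, which leaves (2R,3R)-7 behind.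

**Step 7**
Reactants: 8 bicyclic ketone
Product: 9 bicyclic enone (C13 ketone, C11=C12; C1 and C10 as in 8)
Conditions: IBX, DMSO/toluene, 70 °C
Reagents that add atoms: none
Why: IBX dehydrogenation of a ketone to the enone; only the C12–C11 side can desaturate because C1 is quaternary.

**Step 8**
Reactants: 9 enone
Product: 10 dienyl triflate (C13–OTf, C13=C14, C11=C12)
Conditions: LiN(i-Pr)2, THF, −78 °C; then PhNTf2
Reagents that add atoms: N-phenylbis(trifluoromethanesulfonimide), O=S(=O)(N(c1ccccc1)S(=O)(=O)C(F)(F)F)C(F)(F)F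
Why: Kinetic deprotonation of an enone occurs at the α′ carbon (C14), and O-sulfonylation of the cross-conjugated enolate gives the 2-triflyloxy diene.

**Step 9**
Reactants: 10 dienyl triflate
Product: 11 cyclohexa-1,3-diene (C11=C12–C13=C14) fused to the tetrahydrofuran
Conditions: Pd(OAc)2 (cat.), PPh3, HCO2H, n-Bu3N, DMF, 60 °C
Reagents that add atoms: none
Why: Palladium-catalysed formate reduction of a vinyl triflate (oxidative addition, formate exchange, decarboxylation, reductive elimination) leaves the diene intact.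

**Step 10**
Reactants: 11 diene
Product: 13 cis-ene-diol (C11–OH and C14–OH on the face of the C2 arm, C12=C13), via endoperoxide 12 (not isolated)
Conditions: O2, tetraphenylporphyrin (cat.), visible light, CH2Cl2, −78 °C; then Zn, AcOH, 0 °C
Reagents that add atoms: dioxygen, O=O
Why: Singlet oxygen adds [4+2] to the cis-fixed diene from the face opposite the pseudoaxial C15 methyl (the fused ether holds C9 in the diene plane), setting C11 and C14 cis to each other and anti to C15; zinc then cleaves the O–O bond.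

**Step 11**
Reactants: 13 ene-diol
Product: 14 all-cis C11,C12,C13,C14 tetraol
Conditions: OsO4, TMEDA, CH2Cl2, −78 °C; then aq. Na2SO3, THF, 50 °C
Reagents that add atoms: osmium tetroxide, O=[Os](=O)(=O)=O
Why: Hydrogen-bond-directed dihydroxylation: the OsO4·TMEDA complex is delivered by the two allylic hydroxyl groups to their own face, so C12 and C13 are set cis to C11–O and C14–O.

**Step 12**
Reactants: 14 tetraol
Product: 16 12,14-O-di-tert-butylsilylene 13-acetate (C11–OH free), via silylene diol 15 (not isolated)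
Conditions: t-Bu2Si(OTf)2, 2,6-lutidine, CH2Cl2, 0 °C; then Ac2O, DMAP, 25 °C
Reagents that add atoms: di-tert-butylsilyl bis(trifluoromethanesulfonate), CC(C)(C)[Si](OS(=O)(=O)C(F)(F)F)(OS(=O)(=O)C(F)(F)F)C(C)(C)C; acetic anhydride, CC(=O)OC(C)=O
Why: The silylene bis-triflate bridges the syn-1,3-diaxial C12/C14 hydroxyls as a six-membered ring (1,3-diol-selective silylene formation), which leaves the equatorial C13–OH for DMAP-catalysed acetylation while the tertiary C11–OH stays free.

**Step 13**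
Reactants: 16 silylene acetate
Product: 17 γ-lactone (C9 carbonyl, C9(=O)–O–C20)
Conditions: RuCl3 (cat.), NaIO4, CCl4/MeCN/H2O, 25 °C
Reagents that add atoms: sodium periodate (oxygen delivered through RuO4), [Na+].[O-]I(=O)(=O)=O
Why: RuO4 oxidation of a cyclic ether to a lactone should occur at the C9 methylene, because the C20 methylene is neopentylic and deactivated by the adjacent C11 oxygen; no alkene or free secondary alcohol is present.

**Step 14**
Reactants: 17 lactone
Product: 18 C9 Weinreb amide with free C20–OH and C11–OH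
Conditions: MeNH(OMe)·HCl, AlMe3, CH2Cl2, 0 → 25 °C
Reagents that add atoms: N,O-dimethylhydroxylamine hydrochloride, CNOC.Cl
Why: Aluminium amide aminolysis of a γ-lactone (Weinreb amide formation) frees the C20 hydroxyl; the hindered secondary acetate should react more slowly.

**Step 15**
Reactants: 18 amide diol
Product: 20 spiro-epoxide (C11–O–C20) Weinreb amide, via C20 tosylate 19 (not isolated)
Conditions: TsCl, Et3N, DMAP (cat.), CH2Cl2, 0 °C; then DBU, 25 °C
Reagents that add atoms: none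
Why: Selective sulfonylation of the primary C20–OH, then 3-exo-tet displacement by the tertiary C11 oxygen (Williamson-type epoxide closure); C11 keeps its configuration, so the epoxide oxygen is anti to C15.

**Step 16**
Reactants: 20 epoxy amide
Product: 21 ring A aldehyde (C9 aldehyde)
Conditions: Cp2Zr(H)Cl, THF, 25 °C
Reagents that add atoms: none
Why: Hydrozirconation of the amide carbonyl and collapse of the N,O-acetal on work-up gives the aldehyde; esters, the epoxide and silyl groups are tolerated.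

**Step 17**
Reactants: 22 2-chloro-N-methoxy-N-methylacetamide; 23 4-methoxybenzyl alcohol
Product: 24 N-methoxy-2-(4-methoxybenzyloxy)-N-methylacetamide
Conditions: NaH, THF, 0 → 25 °C
Reagents that add atoms: none
Why: Williamson substitution of an activated α-chloro amide by the benzylic alkoxide.

**Step 18**
Reactants: 24 Weinreb amide; 25 tert-butyldiphenyl(prop-2-ynyloxy)silane
Product: 26 5-(TBDPS-oxy)-1-(PMB-oxy)pent-3-yn-2-one
Conditions: n-BuLi, THF, −78 °C (on 25); then 24, −78 → 0 °C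
Reagents that add atoms: none
Why: The lithium acetylide adds to the Weinreb amide and stops at the chelated tetrahedral intermediate, which gives the ynone on work-up.

**Step 19**
Reactants: 26 ynone
Product: 27 (3Z)-5-(TBDPS-oxy)-4-iodo-1-(PMB-oxy)pent-3-en-2-one
Conditions: NaI, AcOH, 25 °C
Reagents that add atoms: sodium iodide, [Na+].[I-]
Why: Anti hydroiodination of an ynone (conjugate addition of iodide, then protonation) gives the (Z)-β-iodo enone with iodine cis to the carbonyl, which fixes the later C5=C6 geometry.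

**Step 20**
Reactants: 21 ring A aldehyde; 27 iodo enone
Product: 28 aldol adduct (9S-hydroxy, 8,9-syn C8–OPMB, C7 ketone, C5 vinyl iodide)
Conditions: Ipc2BOTf (the enantiomer matched to 21), i-Pr2NEt, CH2Cl2, −78 °C (on 27); then 21, −78 → −20 °C; H2O2, pH 7 buffer, MeOH, 0 °C
Reagents that add atoms: none
Why: Boron aldol reaction of the (Z)-diisopinocampheylboron enolate through a closed chair transition state; the Ipc ligands are chosen to reinforce the 1,3-anti (Felkin) preference of the β-oxygenated aldehyde for Re-face attack, which sets C9 (S), while the C8 centre is removed in step 27.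

**Step 21**
Reactants: 28 aldol adduct
Product: 29 9-acetate 7-alcohol (7S, 1,3-anti to C9)
Conditions: CH3CHO, SmI2 (cat.), THF, −10 °C
Reagents that add atoms: acetaldehyde, CC=O
Why: Evans–Tishchenko reduction: the samarium-bound hemiacetal of the C9 hydroxyl delivers hydride intramolecularly to the C7 ketone, giving the 1,3-anti alcohol and leaving the acetate on O9.

**Step 22**
Reactants: 30 acetylene; 31 hexabutylditin
Product: 32 (Z)-1,2-bis(tributylstannyl)ethene
Conditions: Pd(PPh3)4 (cat.), 1,4-dioxane, 60 °C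
Reagents that add atoms: none
Why: Palladium-catalysed cis-distannation of an alkyne gives the Z isomer by syn addition of the Sn–Sn bond.

**Step 23**
Reactants: 29 vinyl iodide; 32 (Z)-distannane
Product: 33 (3Z,5E)-dienyl stannane (C3–SnBu3)
Conditions: Pd2(dba)3 (cat.), AsPh3, DMF, 25 °C
Reagents that add atoms: none
Why: Stille coupling goes with retention at both alkenes; it is placed after reduction of the C7 ketone so that no cis-dienone, prone to oxa-6π electrocyclisation, is formed.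

**Step 24**
Reactants: 33 dienyl stannane
Product: 34 (3Z,5E)-dienyl iodide (C3–I)
Conditions: I2, CH2Cl2, 0 °C
Reagents that add atoms: iodine, II
Why: Iododestannylation of a vinylstannane goes with retention of alkene geometry.

**Step 25**
Reactants: 34 C7 alcohol; 35 2-bromopropanoyl bromide
Product: 36 C7 2-bromopropanoate (mixture at the CHBr carbon)
Conditions: pyridine, CH2Cl2, 0 °C
Reagents that add atoms: none
Why: Acylation of the allylic secondary alcohol by an acid bromide; the ester both protects O7 and carries C17–C19.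

**Step 26**
Reactants: 36 PMB ether
Product: 37 C8 alcohol
Conditions: DDQ, CH2Cl2/pH 7 buffer, 0 → 25 °C
Reagents that add atoms: none
Why: Oxidative cleavage of a p-methoxybenzyl ether by DDQ; acetates, silyl ethers and the epoxide are inert.

**Step 27**
Reactants: 37 C8 alcohol
Product: 38 C8 ketone
Conditions: Dess–Martin periodinane, NaHCO3, CH2Cl2, 25 °C
Reagents that add atoms: none
Why: Buffered Dess–Martin oxidation of the only free secondary alcohol.

**Step 28**
Reactants: 38 bromo ester ketone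
Product: 39 γ-lactone (8S tertiary alcohol, 17R methyl)
Conditions: SmI2, THF, −78 °C
Reagents that add atoms: none
Why: SmI2 reduces the C–Br bond to a samarium enolate that adds to the C8 ketone (intramolecular Reformatsky reaction); the large C6 and C9 groups should end trans on the new lactone ring and the C17 methyl trans to C9.

**Step 29**
Reactants: 39 lactone
Product: 40 C2 primary alcohol
Conditions: PPTS (cat.), MeOH, 25 °C
Reagents that add atoms: none
Why: Acid-catalysed methanolysis removes the primary TBS ether; the cyclic silylene, the TBDPS ether and the hindered spiro-epoxide should survive PPTS.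

**Step 30**
Reactants: 40 alcohol
Product: 41 C2 aldehyde
Conditions: Dess–Martin periodinane, NaHCO3, CH2Cl2, 0 → 25 °C
Reagents that add atoms: none
Why: Dess–Martin oxidation of the primary alcohol; the tertiary C8–OH cannot be oxidised.

**Step 31**
Reactants: 41 iodo aldehyde
Product: 42 ten-membered-ring allylic alcohol (2S)
Conditions: CrCl2, NiCl2 (cat.), DMSO/THF, 25 °C, high dilution
Reagents that add atoms: none
Why: Nozaki–Hiyama–Kishi cyclisation: the (Z)-vinyl iodide is converted via nickel into a vinylchromium species that adds to the aldehyde, and attack from the face away from the C15 methyl in the product-like trans-fused conformer should give the 2S alcohol.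

**Step 32**
Reactants: 42 macrocyclic alcohol
Product: 43 2,9,13-triacetate
Conditions: Ac2O, pyridine, DMAP (cat.), CH2Cl2, 25 °C
Reagents that add atoms: acetic anhydride, CC(=O)OC(C)=O
Why: Acetylation of the only free secondary alcohol; the tertiary C8–OH next to the lactone is too hindered to react under these conditions.

**Step 33**
Reactants: 43 protected triacetate
Product: 44 Juncin Q
Conditions: HF·pyridine, pyridine, THF, 0 → 25 °C
Reagents that add atoms: none
Why: Buffered fluoride cleaves the 12,14-silylene and the C16 TBDPS ether in one operation; acetates, lactone and epoxide are stable to it.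

**Compound list**
1 | prenol (3-methylbut-2-en-1-ol) | CC(C)=CCO | starting material
2 | allyl bromide | C=CCBr | starting material
3 | allyl prenyl ether | CC(C)=CCOCC=C | intermediate
4 | (2E)-2-methyl-4-(allyloxy)but-2-en-1-ol | C=CCOC/C=C(\C)CO | intermediate
5 | TBS ether of 4 | C=CCOC/C=C(\C)CO[Si](C)(C)C(C)(C)C | intermediate
6 | racemic 4-(allyloxymethyl)-2,2-dichloro-3-methyl-3-(TBS-oxymethyl)cyclobutanone, allyloxymethyl cis to methyl | C=CCOC[C@H]1C(=O)C(Cl)(Cl)[C@]1(C)CO[Si](C)(C)C(C)(C)C | intermediate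
7 | racemic (2S*,3S*)-2-(allyloxymethyl)-3-methyl-3-(TBS-oxymethyl)cyclobutanone | C=CCOC[C@H]1C(=O)C[C@]1(C)CO[Si](C)(C)C(C)(C)C | intermediate
8 | (3aR,7S,7aS)-7-methyl-7-(TBS-oxymethyl)hexahydro-2-benzofuran-5(3H)-one | O=C1C[C@H]2COC[C@@H]2[C@@](C)(CO[Si](C)(C)C(C)(C)C)C1 | intermediate
9 | bicyclic enone (C13 ketone, C11=C12) | O=C1C=C2COC[C@@H]2[C@@](C)(CO[Si](C)(C)C(C)(C)C)C1 | intermediate
10 | dienyl triflate (C13–OTf) | FC(F)(F)S(=O)(=O)OC1=C[C@](C)(CO[Si](C)(C)C(C)(C)C)[C@H]2COCC2=C1 | intermediate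
11 | bicyclic diene (C11=C12–C13=C14) | C1=C[C@](C)(CO[Si](C)(C)C(C)(C)C)[C@H]2COCC2=C1 | intermediate
12 | C11,C14-endoperoxide | C1OC[C@@]23OO[C@@H](C=C2)[C@](C)(CO[Si](C)(C)C(C)(C)C)[C@@H]13 | intermediate (not isolated)
13 | cis-C11,C14-ene-diol | C1OC[C@@]2(O)C=C[C@H](O)[C@](C)(CO[Si](C)(C)C(C)(C)C)[C@@H]12 | intermediate
14 | all-cis C11–C14 tetraol | C1OC[C@@]2(O)[C@H](O)[C@H](O)[C@H](O)[C@](C)(CO[Si](C)(C)C(C)(C)C)[C@@H]12 | intermediate
15 | 12,14-O-di-tert-butylsilylene diol | C1OC[C@@]2(O)[C@@H]3O[Si](C(C)(C)C)(C(C)(C)C)O[C@@H]([C@H]3O)[C@](C)(CO[Si](C)(C)C(C)(C)C)[C@@H]12 | intermediate (not isolated)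
16 | 12,14-O-silylene 13-acetate | C1OC[C@@]2(O)[C@@H]3O[Si](C(C)(C)C)(C(C)(C)C)O[C@@H]([C@H]3OC(C)=O)[C@](C)(CO[Si](C)(C)C(C)(C)C)[C@@H]12 | intermediate
17 | γ-lactone (C9 carbonyl) | O=C1OC[C@@]2(O)[C@@H]3O[Si](C(C)(C)C)(C(C)(C)C)O[C@@H]([C@H]3OC(C)=O)[C@](C)(CO[Si](C)(C)C(C)(C)C)[C@@H]12 | intermediate
18 | C9 Weinreb amide, C11,C20-diol | CON(C)C(=O)[C@H]1[C@@](O)(CO)[C@@H]2O[Si](C(C)(C)C)(C(C)(C)C)O[C@@H]([C@H]2OC(C)=O)[C@]1(C)CO[Si](C)(C)C(C)(C)C | intermediate
19 | C20 tosylate of 18 | CON(C)C(=O)[C@H]1[C@@](O)(COS(=O)(=O)c2ccc(C)cc2)[C@@H]2O[Si](C(C)(C)C)(C(C)(C)C)O[C@@H]([C@H]2OC(C)=O)[C@]1(C)CO[Si](C)(C)C(C)(C)C | intermediate (not isolated)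
20 | spiro-epoxide Weinreb amide | CON(C)C(=O)[C@H]1[C@@]2(CO2)[C@@H]3O[Si](C(C)(C)C)(C(C)(C)C)O[C@@H]([C@H]3OC(C)=O)[C@]1(C)CO[Si](C)(C)C(C)(C)C | intermediate
21 | ring A aldehyde (C9 aldehyde) | O=C[C@H]1[C@@]2(CO2)[C@@H]3O[Si](C(C)(C)C)(C(C)(C)C)O[C@@H]([C@H]3OC(C)=O)[C@]1(C)CO[Si](C)(C)C(C)(C)C | intermediate
22 | 2-chloro-N-methoxy-N-methylacetamide | CON(C)C(=O)CCl | starting material
23 | 4-methoxybenzyl alcohol | COc1ccc(CO)cc1 | starting material
24 | N-methoxy-2-(4-methoxybenzyloxy)-N-methylacetamide | CON(C)C(=O)COCc1ccc(OC)cc1 | intermediate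
25 | tert-butyldiphenyl(prop-2-ynyloxy)silane | C#CCO[Si](C(C)(C)C)(c1ccccc1)c1ccccc1 | starting material
26 | 5-(TBDPS-oxy)-1-(PMB-oxy)pent-3-yn-2-one | COc1ccc(COCC(=O)C#CCO[Si](C(C)(C)C)(c2ccccc2)c2ccccc2)cc1 | intermediate
27 | (3Z)-5-(TBDPS-oxy)-4-iodo-1-(PMB-oxy)pent-3-en-2-one | COc1ccc(COCC(=O)/C=C(\I)CO[Si](C(C)(C)C)(c2ccccc2)c2ccccc2)cc1 | intermediate
28 | aldol adduct (9S-OH, 8-OPMB, C7 ketone, C5–I) | I/C(CO[Si](C(C)(C)C)(c1ccccc1)c1ccccc1)=C\C(=O)[C@H](OCc1ccc(OC)cc1)[C@@H](O)[C@H]1[C@@]2(CO2)[C@@H]3O[Si](C(C)(C)C)(C(C)(C)C)O[C@@H]([C@H]3OC(C)=O)[C@]1(C)CO[Si](C)(C)C(C)(C)C | intermediate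
29 | 9-acetate 7S-alcohol (C5–I) | I/C(CO[Si](C(C)(C)C)(c1ccccc1)c1ccccc1)=C\[C@H](O)[C@H](OCc1ccc(OC)cc1)[C@@H](OC(C)=O)[C@H]1[C@@]2(CO2)[C@@H]3O[Si](C(C)(C)C)(C(C)(C)C)O[C@@H]([C@H]3OC(C)=O)[C@]1(C)CO[Si](C)(C)C(C)(C)C | intermediate
30 | acetylene | C#C | starting material
31 | hexabutylditin | CCCC[Sn](CCCC)(CCCC)[Sn](CCCC)(CCCC)CCCC | starting material
32 | (Z)-1,2-bis(tributylstannyl)ethene | CCCC[Sn](CCCC)(CCCC)/C=C\[Sn](CCCC)(CCCC)CCCC | intermediate
33 | (3Z,5E)-dienyl stannane | CCCC[Sn](CCCC)(CCCC)/C=C\C(CO[Si](C(C)(C)C)(c1ccccc1)c1ccccc1)=C/[C@H](O)[C@H](OCc1ccc(OC)cc1)[C@@H](OC(C)=O)[C@H]1[C@@]2(CO2)[C@@H]3O[Si](C(C)(C)C)(C(C)(C)C)O[C@@H]([C@H]3OC(C)=O)[C@]1(C)CO[Si](C)(C)C(C)(C)C | intermediate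
34 | (3Z,5E)-dienyl iodide, C7 alcohol | I/C=C\C(CO[Si](C(C)(C)C)(c1ccccc1)c1ccccc1)=C/[C@H](O)[C@H](OCc1ccc(OC)cc1)[C@@H](OC(C)=O)[C@H]1[C@@]2(CO2)[C@@H]3O[Si](C(C)(C)C)(C(C)(C)C)O[C@@H]([C@H]3OC(C)=O)[C@]1(C)CO[Si](C)(C)C(C)(C)C | intermediate
35 | 2-bromopropanoyl bromide | CC(Br)C(Br)=O | starting material
36 | C7 2-bromopropanoate | I/C=C\C(CO[Si](C(C)(C)C)(c1ccccc1)c1ccccc1)=C/[C@H](OC(=O)C(C)Br)[C@H](OCc1ccc(OC)cc1)[C@@H](OC(C)=O)[C@H]1[C@@]2(CO2)[C@@H]3O[Si](C(C)(C)C)(C(C)(C)C)O[C@@H]([C@H]3OC(C)=O)[C@]1(C)CO[Si](C)(C)C(C)(C)C | intermediate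
37 | C8 alcohol | I/C=C\C(CO[Si](C(C)(C)C)(c1ccccc1)c1ccccc1)=C/[C@H](OC(=O)C(C)Br)[C@H](O)[C@@H](OC(C)=O)[C@H]1[C@@]2(CO2)[C@@H]3O[Si](C(C)(C)C)(C(C)(C)C)O[C@@H]([C@H]3OC(C)=O)[C@]1(C)CO[Si](C)(C)C(C)(C)C | intermediate
38 | C8 ketone | I/C=C\C(CO[Si](C(C)(C)C)(c1ccccc1)c1ccccc1)=C/[C@H](OC(=O)C(C)Br)C(=O)[C@@H](OC(C)=O)[C@H]1[C@@]2(CO2)[C@@H]3O[Si](C(C)(C)C)(C(C)(C)C)O[C@@H]([C@H]3OC(C)=O)[C@]1(C)CO[Si](C)(C)C(C)(C)C | intermediate
39 | γ-lactone (7S,8S,17R), C2–OTBS | I/C=C\C(CO[Si](C(C)(C)C)(c1ccccc1)c1ccccc1)=C/[C@@H]1OC(=O)[C@H](C)[C@@]1(O)[C@@H](OC(C)=O)[C@H]1[C@@]2(CO2)[C@@H]3O[Si](C(C)(C)C)(C(C)(C)C)O[C@@H]([C@H]3OC(C)=O)[C@]1(C)CO[Si](C)(C)C(C)(C)C | intermediate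
40 | C2 primary alcohol | I/C=C\C(CO[Si](C(C)(C)C)(c1ccccc1)c1ccccc1)=C/[C@@H]1OC(=O)[C@H](C)[C@@]1(O)[C@@H](OC(C)=O)[C@H]1[C@@]2(CO2)[C@@H]3O[Si](C(C)(C)C)(C(C)(C)C)O[C@@H]([C@H]3OC(C)=O)[C@]1(C)CO | intermediate
41 | C2 aldehyde | I/C=C\C(CO[Si](C(C)(C)C)(c1ccccc1)c1ccccc1)=C/[C@@H]1OC(=O)[C@H](C)[C@@]1(O)[C@@H](OC(C)=O)[C@H]1[C@@]2(CO2)[C@@H]3O[Si](C(C)(C)C)(C(C)(C)C)O[C@@H]([C@H]3OC(C)=O)[C@]1(C)C=O | intermediate
42 | macrocyclic 2S-alcohol (12,14-silylene, 16-OTBDPS, 9,13-diacetate) | CC(=O)O[C@H]1[C@@H](O[Si]4(C(C)(C)C)C(C)(C)C)[C@]2(CO2)[C@@H]2[C@H](OC(C)=O)[C@@]3(O)[C@H](/C=C(CO[Si](C(C)(C)C)(c5ccccc5)c5ccccc5)\C=C/[C@H](O)[C@@]2(C)[C@H]1O4)OC(=O)[C@@H]3C | intermediate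
43 | protected 2,9,13-triacetate | CC(=O)O[C@H]1[C@@H](O[Si]4(C(C)(C)C)C(C)(C)C)[C@]2(CO2)[C@@H]2[C@H](OC(C)=O)[C@@]3(O)[C@H](/C=C(CO[Si](C(C)(C)C)(c5ccccc5)c5ccccc5)\C=C/[C@H](OC(C)=O)[C@@]2(C)[C@H]1O4)OC(=O)[C@@H]3C | intermediate
44 | Juncin Q | CC(=O)O[C@H]1[C@@H](O)[C@]2(CO2)[C@@H]2[C@H](OC(C)=O)[C@@]3(O)[C@H](/C=C(CO)\C=C/[C@H](OC(C)=O)[C@@]2(C)[C@H]1O)OC(=O)[C@@H]3C | target

**Totals**
Total step count: 33. Longest linear sequence: 29 steps (steps 1–16, 20, 21 and 23–33).

**Steps most likely to fail**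

Step 6. The chiral rhodium catalyst may discriminate poorly between the two enantiomers of 7, or β-alkoxide loss from the rhodacycle may compete, so that 8 is formed with low enantiomeric purity. The fallback separates the enantiomers before the C–C activation. It sets out from 7: reduction with BH3·SMe2 and the (S)-methyl oxazaborolidine catalyst (Corey–Bakshi–Shibata reduction) should give two diastereomeric alcohols, (1R,2S,3S)-cyclobutanol F1 and (1R,2R,3R)-cyclobutanol F2, one from each enantiomer, separable on silica. Dess–Martin oxidation of F1 gives enantiopure (2S,3S)-cyclobutanone F3, which is ring-expanded with an achiral rhodium catalyst ([Rh(cod)Cl]2, P(C6F5)3, 1,4-dioxane, 80 °C) and comes back to the route at 8.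

Step 28. SmI2 may cleave the α-acyloxy ketone reductively faster than the enolate closes, or the aldol may close on the wrong ketone face. The fallback forms the C8–C17 bond intermolecularly under zinc-chelate control. It sets out from 34: TESOTf and 2,6-lutidine give C7 triethylsilyl ether F4, DDQ gives C8 alcohol F5, Dess–Martin oxidation gives ketone F6, and PPTS in MeOH at 0 °C gives α-hydroxy ketone F7. The Reformatsky reagent from ethyl 2-bromopropanoate and Zn then adds to the zinc-alkoxide chelate from the face opposite C6 to give hydroxy ester F8, which lactonises onto O7 and comes back to the route at 39.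

Step 31. The vinylchromium species may add to the aldehyde with poor facial selectivity, so that the C2 epimer dominates. The fallback sets C2 after ring closure by reagent-controlled reduction. It sets out from 41: the cyclisation mixture containing 2-epi alcohol F9 is oxidised with Dess–Martin periodinane to macrocyclic dienone F10 (kept cold), which is reduced with the oxazaborolidine catalyst and catecholborane at −78 °C and comes back to the route at 42.

**Further compounds**
F1 | step 6 | (1R,2S,3S)-2-(allyloxymethyl)-3-methyl-3-(TBS-oxymethyl)cyclobutanol | C=CCOC[C@H]1[C@H](O)C[C@]1(C)CO[Si](C)(C)C(C)(C)C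
F2 | step 6 | (1R,2R,3R)-2-(allyloxymethyl)-3-methyl-3-(TBS-oxymethyl)cyclobutanol | C=CCOC[C@@H]1[C@H](O)C[C@@]1(C)CO[Si](C)(C)C(C)(C)C
F3 | step 6 | (2S,3S)-2-(allyloxymethyl)-3-methyl-3-(TBS-oxymethyl)cyclobutanone, single enantiomer | C=CCOC[C@H]1C(=O)C[C@]1(C)CO[Si](C)(C)C(C)(C)C
F4 | step 28 | C7 triethylsilyl ether of 34 | I/C=C\C(CO[Si](C(C)(C)C)(c1ccccc1)c1ccccc1)=C/[C@H](O[Si](CC)(CC)CC)[C@H](OCc1ccc(OC)cc1)[C@@H](OC(C)=O)[C@H]1[C@@]2(CO2)[C@@H]3O[Si](C(C)(C)C)(C(C)(C)C)O[C@@H]([C@H]3OC(C)=O)[C@]1(C)CO[Si](C)(C)C(C)(C)C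
F5 | step 28 | C8 alcohol, C7 triethylsilyl ether | I/C=C\C(CO[Si](C(C)(C)C)(c1ccccc1)c1ccccc1)=C/[C@H](O[Si](CC)(CC)CC)[C@H](O)[C@@H](OC(C)=O)[C@H]1[C@@]2(CO2)[C@@H]3O[Si](C(C)(C)C)(C(C)(C)C)O[C@@H]([C@H]3OC(C)=O)[C@]1(C)CO[Si](C)(C)C(C)(C)C
F6 | step 28 | C8 ketone, C7 triethylsilyl ether | I/C=C\C(CO[Si](C(C)(C)C)(c1ccccc1)c1ccccc1)=C/[C@H](O[Si](CC)(CC)CC)C(=O)[C@@H](OC(C)=O)[C@H]1[C@@]2(CO2)[C@@H]3O[Si](C(C)(C)C)(C(C)(C)C)O[C@@H]([C@H]3OC(C)=O)[C@]1(C)CO[Si](C)(C)C(C)(C)C
F7 | step 28 | C7-hydroxy C8 ketone | I/C=C\C(CO[Si](C(C)(C)C)(c1ccccc1)c1ccccc1)=C/[C@H](O)C(=O)[C@@H](OC(C)=O)[C@H]1[C@@]2(CO2)[C@@H]3O[Si](C(C)(C)C)(C(C)(C)C)O[C@@H]([C@H]3OC(C)=O)[C@]1(C)CO[Si](C)(C)C(C)(C)C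
F8 | step 28 | C7,C8-dihydroxy ethyl ester (Reformatsky adduct) | I/C=C\C(CO[Si](C(C)(C)C)(c1ccccc1)c1ccccc1)=C/[C@H](O)[C@@](O)([C@@H](C)C(=O)OCC)[C@@H](OC(C)=O)[C@H]1[C@@]2(CO2)[C@@H]3O[Si](C(C)(C)C)(C(C)(C)C)O[C@@H]([C@H]3OC(C)=O)[C@]1(C)CO[Si](C)(C)C(C)(C)C
F9 | step 31 | 2-epi alcohol (2R epimer of 42) | CC(=O)O[C@H]1[C@@H](O[Si]4(C(C)(C)C)C(C)(C)C)[C@]2(CO2)[C@@H]2[C@H](OC(C)=O)[C@@]3(O)[C@H](/C=C(CO[Si](C(C)(C)C)(c5ccccc5)c5ccccc5)\C=C/[C@@H](O)[C@@]2(C)[C@H]1O4)OC(=O)[C@@H]3C
F10 | step 31 | macrocyclic dienone (C2 ketone) | CC(=O)O[C@H]1[C@@H](O[Si]4(C(C)(C)C)C(C)(C)C)[C@]2(CO2)[C@@H]2[C@H](OC(C)=O)[C@@]3(O)[C@H](/C=C(CO[Si](C(C)(C)C)(c5ccccc5)c5ccccc5)\C=C/C(=O)[C@@]2(C)[C@H]1O4)OC(=O)[C@@H]3C
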